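A colleague asked us for a quick number on four flasks, with the hunch that more coupling partner means more product.

| flask | starting material | coupling partner | remark | time |
|---|---|---|---|---|
| gamma | 6.7 mM (in portions, 4) | 10 mM | run made earlier; portions every 6.0 s |  |
| eta | 20 mM (in portions, 4) | 10 mM | run made earlier; portions every 6.0 s |  |
| Saturday's | 10 mM (in portions, 4) | 10.0 mM | the portions of starting material follow each other after 6.0 s, the first at the start | 15 min |
| Tuesday's | 10 mM (in portions, 4) | 30.0 mM | the portions of starting material follow each other after 6.0 s, the first at the start | 15 min |
| Wednesday's | 10 mM (in portions, 4) | 100 mM | the portions of starting material follow each other after 6.0 s, the first at the start | 15 min |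
| Sunday's | 10 mM (in portions, 4) | 300 mM | the portions of starting material follow each other after 6.0 s, the first at the start | 15 min |

| run | time / min | product / % | starting material / % |
|---|---|---|---|
| gamma | 0.667 | 3 | 80 |
| gamma | 1.33 | 0 | 64 |
| gamma | 2.00 | 0 | 53 |
| gamma | 3.00 | 4 | 47 |
| gamma | 5.00 | 5 | 36 |
| gamma | 10.0 | 21 | 30 |
| eta | 0.667 | 0 | 85 |
| eta | 2.00 | 2 | 70 |
| eta | 3.00 | 4 | 68 |
| eta | 5.00 | 5 | 65 |
| eta | 6.00 | 11 | 63 |
| eta | 10.0 | 14 | 59 |

(scatter of a reading: 2 percentage points)

- [product] at the end for Saturday's, Tuesday's, Wednesday's, Sunday's, in this order
- the shape of the row from first to last (falls, then rises / falls all the way / rises all the way / rises, then falls / hardly changes)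

- "hardly changes" means that all values lie within two and a half points (for a concentration: within two and a half percent of the largest)

We begin with what the runs show plainly. In the gamma run at 10.0 min, starting material reads 30% and product 21%, so by these readings 49.0% of the charge is in neither form.

What we can reckon is the pace of that loss. We freeze [coupling partner] at its charge, which makes the loss pseudo-first-order. The portions enter on average 9.00 s after the start, so we count the first reading of each run from then. Gamma gives 0.432 min⁻¹ and eta 0.314 min⁻¹. Each rests on a reading with a scatter of 2 percentage points, so we take the mean, 0.373 min⁻¹. From it we carry one quantity, 1.86 min: the time in which [starting material] halves with [coupling partner] held at 10 mM. We suppose that it shrinks in proportion as the charge of coupling partner grows; gamma and eta hold the same charge of it, so they do not test this. On that supposition it becomes 3.72 s for Sunday's, shorter than the spacing of 6.0 s, so we expect each portion to be more than half gone before the next arrives. There the coupling partner outweighs the starting material 30.0 to one, so the freeze is fair at the start; on Saturday's, with equal charges, it is rough. This reckoning gives pace, not yield, so it gives no row of its own.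

The forecast rests on its own constants and gives 3 mM, 4.7 mM, 5.1 mM and 5.2 mM, a row that rises all the way: “The row rises and levels off, assuming no inhibition by excess partner.”

The flasks give 2.73 mM, 3.51 mM, 1.78 mM and 0.724 mM, a row that rises, then falls, turning at 22 mM of coupling partner.

    intermediate B ⇌ product (K = 0.940, k = 0.00280 s⁻¹)
    intermediate A → intermediate B (k = 0.00790 s⁻¹)
    starting material + coupling partner → intermediate A (k = 1.00 M⁻¹ s⁻¹)
    coupling partner ⇌ dormant form (K = 10.0, k = 0.00370 s⁻¹)
    coupling partner + intermediate A ⇌ intermediate C (K = 460 M⁻¹, k = 4.80 M⁻¹ s⁻¹)

On Saturday's, 15 min is 8.06 of our half-lives, yet coupling partner was down to 5.97% of its charge at 7.50 min, and 35.3% of the starting material still stood at 15.0 min. On Sunday's, with our reckoned half-life of 3.72 s, starting material stood at 5.91% of the whole charge at 0.300 min, just before the last addition, while intermediate C already held 66.6%, and the slow addition made no difference to [product] at the end; at 15.0 min Sunday's held 74.7% as intermediate C, more than the 13.4% as intermediate B, and 7.24% as product.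

Readings and results come from a simulation on assumed constants; the scatter is artificial.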